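**Retrosynthetic overview**

1. Numbering used throughout: five-membered ring C1(OAc)–C2H2–C3(CH3)–C9H–C10(OH)(iPr); seven-membered ring C3–C4(OH)–C5H2–C6(CH3)=C7H–C8(O-aroyl)–C9.
2. Endgame on a cis-fused hydroazulene: aroyl ester and acetate last; C8–OH by 1,2-reduction of the dienone C8(=O)–C7=C6–C5=C4; C4–OH by epoxidation of C4=C5 and palladium/formate opening; the C1/C10 cis-diol by dihydroxylation of C1=C10; isopropyl by cross-coupling of a C10 enol triflate.
3. Key disconnection C2–C3: anionic oxy-Cope rearrangement of an 8-vinylbicyclo[3.2.1]octa-3,6-dien-8-ol, with the enolate trapped as the C10 triflate. The enabling feature is the cis C3/C9 ring fusion together with oxygen on C10: once C10 is also bonded to C5, the chain C2=C1–C10(O)–C5–C4=C3 is a 3-oxy-hexa-1,5-diene held in a boat.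
4. Bicyclo[3.2.1] core: gold-catalysed 6-endo-dig closure (C5–C6) of a cyclopentane-1,3-dione enol ether onto a propargylic ether. Absolute configuration comes from one catalytic transfer hydrogenation with dynamic kinetic resolution (C8 and C9); C8 is later erased, and C9 relays C3, C1, C10, C4 and the final C8.
5. Ring order: cyclopentenone (bought) → six-membered ring of the bicycle (step 4) → five- and seven-membered rings of the target together (step 9: five-membered ring closes, six-membered ring expands to seven).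

Key step: step 9

Remark: compounds 2 and 26 are taken as catalogue reagents, and the syn diastereomer is assumed in step 2 (either sense can be steered to the correct C9 configuration by the catalyst enantiomer). In the bicyclic names, exo means syn to the one-carbon bridge; absolute configurations are as in the SMILES.

**Route**

Step 1
Reactants: 1 3-ethoxycyclopent-2-en-1-one; 2 N-methoxy-N-methylbut-2-ynamide
Product: 4 5-(but-2-ynoyl)-3-ethoxycyclopent-2-en-1-one (labile at C9), via lithium dienolate 3 (not isolated)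
Conditions: LiN(iPr)2 (1.1 equiv), THF, −78 °C; then 2, −78 → −40 °C; aq NH4Cl
Reagents that add atoms: none
Why: Crossed Claisen acylation of the kinetic α′-lithium dienolate by the Weinreb amide, whose chelated tetrahedral adduct survives until the quench, so the acidic 1,3-diketone appears only on work-up.

Step 2
Reactants: 4 5-(but-2-ynoyl)-3-ethoxycyclopent-2-en-1-one
Product: 5 (5R)-3-ethoxy-5-[(1R)-1-hydroxybut-2-yn-1-yl]cyclopent-2-en-1-one
Conditions: RuCl(p-cymene)[(R,R)-TsDPEN] (2 mol%), HCO2H–Et3N (5:2), CH2Cl2, rt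
Reagents that add atoms: none
Why: Noyori-type asymmetric transfer hydrogenation of the ynone with dynamic kinetic resolution: the catalyst sets C8 (alkynyl as the π-substituent), the enolisable C9 centre racemises under Et3N and is drained through the faster-reducing epimer to the syn product expected for Felkin-type hydride delivery, the vinylogous ester carbonyl stays inert, and the minor diastereomer is removed by chromatography.

Step 3
Reactants: 5 (5R)-3-ethoxy-5-[(1R)-1-hydroxybut-2-yn-1-yl]cyclopent-2-en-1-one
Product: 6 (5R)-3-ethoxy-5-[(1R)-1-(triisopropylsilyloxy)but-2-yn-1-yl]cyclopent-2-en-1-one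
Conditions: iPr3SiOTf, 2,6-lutidine, CH2Cl2, −78 → 0 °C
Reagents that add atoms: triisopropylsilyl trifluoromethanesulfonate (CC(C)[Si](OS(=O)(=O)C(F)(F)F)(C(C)C)C(C)C)
Why: Silylation of the hindered propargylic alcohol with the silyl triflate gives a bulky ether that should neither migrate under the later alkoxide conditions nor allow retro-aldol cleavage.

Step 4
Reactants: 6 (5R)-3-ethoxy-5-[(1R)-1-(triisopropylsilyloxy)but-2-yn-1-yl]cyclopent-2-en-1-one
Product: 7 4-methyl-2-exo-(triisopropylsilyloxy)bicyclo[3.2.1]oct-3-ene-6,8-dione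
Conditions: [Au(NCMe)(JohnPhos)]SbF6 (5 mol%; JohnPhos = 2-(di-tert-butylphosphino)biphenyl), CH2Cl2, H2O (2 equiv), rt
Reagents that add atoms: water (O)
Why: Monovalent-gold Conia-ene-type 6-endo-dig carbocyclisation: the enol-ether carbon C5 attacks the π-activated alkyne at the methyl-bearing C6, remote from the propargylic oxygen (the 5-exo mode would give a more strained bicyclo[2.2.1] skeleton), water hydrolyses the ethoxy oxocarbenium ion to the C4 ketone, and C5 is forced cis to C9 by the bridge.

Step 5
Reactants: 7 4-methyl-2-exo-(triisopropylsilyloxy)bicyclo[3.2.1]oct-3-ene-6,8-dione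
Product: 9 4,7-exo-dimethyl-2-exo-(triisopropylsilyloxy)bicyclo[3.2.1]oct-3-ene-6,8-dione, via lithium enolate 8 (not isolated)
Conditions: LiN(SiMe3)2 (1.05 equiv), THF, −78 °C; MeI, −78 → −40 °C
Reagents that add atoms: iodomethane (CI)
Why: Enolate alkylation at C3, the only enolisable site because every other α-carbon is a bridgehead; methyl iodide should enter from the exo face, and the new centre is erased in step 6.

Step 6
Reactants: 9 4,7-exo-dimethyl-2-exo-(triisopropylsilyloxy)bicyclo[3.2.1]oct-3-ene-6,8-dione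
Product: 11 4,7-dimethyl-8-oxo-2-exo-(triisopropylsilyloxy)bicyclo[3.2.1]octa-3,6-dien-6-yl trifluoromethanesulfonate, via potassium enolate 10 (not isolated)
Conditions: KN(SiMe3)2, THF, −78 °C; PhNTf2, −78 → 0 °C
Reagents that add atoms: N-phenylbis(trifluoromethanesulfonimide) (O=S(=O)(N(c1ccccc1)S(=O)(=O)C(F)(F)F)C(F)(F)F)
Why: O-Sulfonylation of the tetrasubstituted potassium enolate, formed from the only enolisable hydrogen left, gives the enol triflate regiospecifically.

Step 7
Reactants: 11 4,7-dimethyl-8-oxo-2-exo-(triisopropylsilyloxy)bicyclo[3.2.1]octa-3,6-dien-6-yl trifluoromethanesulfonate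
Product: 12 4,7-dimethyl-2-exo-(triisopropylsilyloxy)bicyclo[3.2.1]octa-3,6-dien-8-one
Conditions: Pd(OAc)2 (5 mol%), PPh3 (10 mol%), HCO2H, Bu3N, DMF, 40 °C
Reagents that add atoms: none
Why: Palladium-catalysed formate reduction of the alkenyl triflate (oxidative addition, formate decarboxylation, C–H reductive elimination) installs the C3(CH3)=C4H bridge and leaves the bridging ketone and silyl ether untouched.

Step 8
Reactants: 12 4,7-dimethyl-2-exo-(triisopropylsilyloxy)bicyclo[3.2.1]octa-3,6-dien-8-one
Product: 13 8-ethenyl-4,7-dimethyl-2-exo-(triisopropylsilyloxy)bicyclo[3.2.1]octa-3,6-dien-8-ol (vinyl syn to the C6=C7 bridge of the bicycle)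
Conditions: CH2=CHMgBr, CeCl3, THF, −78 °C; aq NH4Cl
Reagents that add atoms: vinylmagnesium bromide (C=C[Mg]Br)
Why: Organocerium 1,2-addition to the non-enolisable strained ketone; the nucleophile should come over the flat two-carbon alkene bridge because the pseudo-axial exo silyloxy group screens the face above the three-carbon bridge, which sets C10 with the vinyl group syn to C3=C4.

Step 9
Reactants: 13 8-ethenyl-4,7-dimethyl-2-exo-(triisopropylsilyloxy)bicyclo[3.2.1]octa-3,6-dien-8-ol
Product: 16 cis-fused C10 enol triflate (C10(OTf)=C1; C3 methyl; C4=C5–C6(CH3)=C7 diene; C8 silyl ether), via potassium alkoxide 14 (not isolated), via potassium enolate 15 (not isolated)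
Conditions: KH, 18-crown-6, THF, 0 °C → rt; then N-(5-chloropyridin-2-yl)bis(trifluoromethanesulfonimide), −78 → 0 °C; aq NH4Cl
Reagents that add atoms: N-(5-chloropyridin-2-yl)bis(trifluoromethanesulfonimide) (O=S(=O)(N(c1ccc(Cl)cn1)S(=O)(=O)C(F)(F)F)C(F)(F)F)
Why: Deprotonation gives alkoxide 14, whose 3-oxido-1,5-diene C2=C1–C10(O−)–C5–C4=C3 undergoes a concerted charge-accelerated [3,3]-sigmatropic shift through the boat transition state enforced by the bicycle, forming C2–C3 and breaking C10–C5, and enolate 15 is then O-sulfonylated. The closest precedent is the anionic oxy-Cope rearrangement of syn-7-vinylnorbornen-7-ols and 2-vinylbicyclo[2.2.2]octenols to cis-fused bicyclic enolates with in-situ enol triflate formation. The five-membered ring (C1, C2, C3, C9, C10) closes by suprafacial bonding of the vinyl terminus C2 to C3 on the face of the C3=C4 bridge that carries C10, while the seven-membered ring arises by expansion of the six-membered ring when the C10–C5 bridge bond is released. The only new stereocentre, quaternary C3, is fixed relative to C9 by the bridged framework: C2 must arrive syn to the C9–C10 bond, so the methyl ends cis to H-9 (cis fusion), and C9 passes unchanged. The step needs periselectivity ([3,3] over alkoxide fragmentation or a [1,3] shift) and regiodefined enolate capture; these are secured by the syn-vinyl geometry from step 8, the strain released from the bicyclo[3.2.1]octadiene, the geometric impossibility of a Cope shift through the C6=C7 bridge (vinyl anti to it), and trapping at −78 °C before proton transfer.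

Step 10
Reactants: 16 cis-fused C10 enol triflate
Product: 17 cis-fused C10-isopropyl triene with C8 triisopropylsilyl ether
Conditions: iPrZnBr, Pd(OAc)2 (3 mol%), CPhos (6 mol%), THF, rt
Reagents that add atoms: isopropylzinc bromide (CC(C)[Zn]Br)
Why: Negishi cross-coupling of the alkenyl triflate with the secondary alkylzinc; the bulky biarylphosphine should favour reductive elimination over β-hydride isomerisation to n-propyl.

Step 11
Reactants: 17 cis-fused C10-isopropyl triene with C8 triisopropylsilyl ether
Product: 18 C8 dienylic alcohol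
Conditions: Bu4NF, THF, 0 °C → rt
Reagents that add atoms: none
Why: Fluoride cleavage of the silyl ether.

Step 12
Reactants: 18 C8 dienylic alcohol
Product: 19 dienone C8(=O)–C7=C6(CH3)–C5=C4 with C1=C10(iPr)
Conditions: Dess–Martin periodinane, pyridine, CH2Cl2, 0 °C
Reagents that add atoms: none
Why: Buffered Dess–Martin oxidation of the dienylic alcohol should give the linearly conjugated dienone without epimerising C9; the C8 centre, having done its relay work, is erased.

Step 13
Reactants: 19 dienone with C1=C10(iPr)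
Product: 20 C1,C10-cis-diol dienone
Conditions: OsO4 (5 mol%), 4-methylmorpholine N-oxide, acetone–H2O, 0 °C → rt
Reagents that add atoms: 4-methylmorpholine N-oxide (C[N+]1([O-])CCOCC1); water (O)
Why: Upjohn dihydroxylation: OsO4 should select the isolated electron-rich C1=C10 alkene over the electron-poor dienone alkenes and add to the convex face of the cis-fused bicycle (the face of H-9 and the C3 methyl), setting C1 and C10 in one event.

Step 14
Reactants: 20 C1,C10-cis-diol dienone
Product: 21 C1 acetate C10 tertiary alcohol dienone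
Conditions: Ac2O, pyridine, DMAP (cat.), CH2Cl2, 0 °C → rt
Reagents that add atoms: acetic anhydride (CC(=O)OC(C)=O)
Why: DMAP-catalysed acetylation is confined to the secondary C1 hydroxyl; the tertiary C10 hydroxyl does not react.

Step 15
Reactants: 21 C1 acetate C10 tertiary alcohol dienone
Product: 22 C4,C5-epoxy enone (epoxide oxygen cis to the C3 methyl)
Conditions: mCPBA, NaHCO3, CH2Cl2, 0 °C
Reagents that add atoms: 3-chloroperoxybenzoic acid (O=C(OO)c1cccc(Cl)c1)
Why: Prilezhaev epoxidation: the peracid should take the γ,δ-alkene C4=C5 (the α,β-alkene is deactivated) from the convex face, the five-membered ring screening the other, which sets C4.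

Step 16
Reactants: 22 C4,C5-epoxy enone
Product: 23 C4 alcohol enone (C5H2; C6=C7–C8=O)
Conditions: Pd2(dba)3·CHCl3 (2.5 mol%), PBu3 (10 mol%), HCO2H, Et3N, dioxane, rt
Reagents that add atoms: none
Why: Palladium-catalysed formate hydrogenolysis of the alkenyl oxirane (Tsuji–Trost-type ionisation at C5 by zerovalent palladium, then hydride transfer from palladium to C5) gives the homoallylic alcohol with the enone kept in conjugation and C4 untouched.

Step 17
Reactants: 23 C4 alcohol enone
Product: 24 C4 triethylsilyl ether enone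
Conditions: Et3SiOTf, 2,6-lutidine, CH2Cl2, −78 °C
Reagents that add atoms: triethylsilyl trifluoromethanesulfonate (CC[Si](CC)(CC)OS(=O)(=O)C(F)(F)F)
Why: Low-temperature silylation masks the secondary C4 hydroxyl for the later acylation; the tertiary C10 hydroxyl is slower, and any silyl ether formed there would fall off in step 20.

Step 18
Reactants: 24 C4 triethylsilyl ether enone
Product: 25 C8 allylic alcohol (hydroxyl cis to C10)
Conditions: NaBH4, CeCl3·7H2O, MeOH, −78 → −40 °C
Reagents that add atoms: none
Why: Luche 1,2-reduction; hydride should attack C8 from the convex face, anti to C10 and its isopropyl group, which sets C8.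

Step 19
Reactants: 25 C8 allylic alcohol; 26 4-(tert-butyldimethylsilyloxy)benzoic acid
Product: 27 bis-silyl-protected target
Conditions: EDC·HCl, DMAP, CH2Cl2, rt → 40 °C
Reagents that add atoms: none
Why: Steglich esterification of the only free secondary hydroxyl with the silyl-protected acid.

Step 20
Reactants: 27 bis-silyl-protected target
Product: 28 CNP0146780.2
Conditions: Bu4NF, AcOH (1:1), THF, 0 °C
Reagents that add atoms: none
Why: Buffered fluoride removes the aryl and the C4 silyl ethers without acyl migration or ester cleavage.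

**Compound list**

1 | 3-ethoxycyclopent-2-en-1-one | CCOC1=CC(=O)CC1 | starting material
2 | N-methoxy-N-methylbut-2-ynamide | CC#CC(=O)N(C)OC | starting material
3 | lithium 3-ethoxycyclopenta-1,3-dien-1-olate | [Li+].CCOC1=CC([O-])=CC1 | intermediate
4 | 5-(but-2-ynoyl)-3-ethoxycyclopent-2-en-1-one | CCOC1=CC(=O)C(C(=O)C#CC)C1 | intermediate
5 | (5R)-3-ethoxy-5-[(1R)-1-hydroxybut-2-yn-1-yl]cyclopent-2-en-1-one | CCOC1=CC(=O)[C@@H]([C@@H](O)C#CC)C1 | intermediate
6 | (5R)-3-ethoxy-5-[(1R)-1-(triisopropylsilyloxy)but-2-yn-1-yl]cyclopent-2-en-1-one | CCOC1=CC(=O)[C@@H]([C@@H](O[Si](C(C)C)(C(C)C)C(C)C)C#CC)C1 | intermediate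
7 | 4-methyl-2-exo-(triisopropylsilyloxy)bicyclo[3.2.1]oct-3-ene-6,8-dione | O=C1[C@H]2[C@@H](O[Si](C(C)C)(C(C)C)C(C)C)C=C(C)[C@@H]1C(=O)C2 | intermediate
8 | lithium enolate of 7 | [Li+].O=C1[C@H]2[C@@H](O[Si](C(C)C)(C(C)C)C(C)C)C=C(C)[C@@H]1C([O-])=C2 | intermediate
9 | 4,7-exo-dimethyl-2-exo-(triisopropylsilyloxy)bicyclo[3.2.1]oct-3-ene-6,8-dione | O=C1[C@H]2[C@@H](O[Si](C(C)C)(C(C)C)C(C)C)C=C(C)[C@@H]1C(=O)[C@H]2C | intermediate
10 | potassium enolate of 9 | [K+].O=C1[C@H]2[C@@H](O[Si](C(C)C)(C(C)C)C(C)C)C=C(C)[C@@H]1C([O-])=C2C | intermediate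
11 | 4,7-dimethyl-8-oxo-2-exo-(triisopropylsilyloxy)bicyclo[3.2.1]octa-3,6-dien-6-yl trifluoromethanesulfonate | O=C1[C@H]2[C@@H](O[Si](C(C)C)(C(C)C)C(C)C)C=C(C)[C@@H]1C(OS(=O)(=O)C(F)(F)F)=C2C | intermediate
12 | 4,7-dimethyl-2-exo-(triisopropylsilyloxy)bicyclo[3.2.1]octa-3,6-dien-8-one | O=C1[C@H]2[C@@H](O[Si](C(C)C)(C(C)C)C(C)C)C=C(C)[C@@H]1C=C2C | intermediate
13 | 8-ethenyl-4,7-dimethyl-2-exo-(triisopropylsilyloxy)bicyclo[3.2.1]octa-3,6-dien-8-ol, vinyl syn to the C6=C7 bridge | C=C[C@]1(O)[C@H]2[C@@H](O[Si](C(C)C)(C(C)C)C(C)C)C=C(C)[C@@H]1C=C2C | intermediate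
14 | potassium alkoxide of 13 | [K+].C=C[C@]1([O-])[C@H]2[C@@H](O[Si](C(C)C)(C(C)C)C(C)C)C=C(C)[C@@H]1C=C2C | intermediate
15 | potassium enolate (C10–O−, C1=C10) of the cis-fused hydroazulenone | [K+].[O-]C1=CC[C@]2(C)C=CC(C)=C[C@H](O[Si](C(C)C)(C(C)C)C(C)C)[C@H]12 | intermediate
16 | cis-3a,6-dimethyl-8-(triisopropylsilyloxy)-3,3a,8,8a-tetrahydroazulen-1-yl trifluoromethanesulfonate | FC(F)(F)S(=O)(=O)OC1=CC[C@]2(C)C=CC(C)=C[C@H](O[Si](C(C)C)(C(C)C)C(C)C)[C@H]12 | intermediate
17 | cis-3a,6-dimethyl-1-(propan-2-yl)-8-(triisopropylsilyloxy)-3,3a,8,8a-tetrahydroazulene | CC(C)C1=CC[C@]2(C)C=CC(C)=C[C@H](O[Si](C(C)C)(C(C)C)C(C)C)[C@H]12 | intermediate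
18 | cis-3a,6-dimethyl-1-(propan-2-yl)-3,3a,8,8a-tetrahydroazulen-8-ol | CC(C)C1=CC[C@]2(C)C=CC(C)=C[C@H](O)[C@H]12 | intermediate
19 | cis-3a,6-dimethyl-1-(propan-2-yl)-3a,8a-dihydro-3H-azulen-8-one | CC(C)C1=CC[C@]2(C)C=CC(C)=CC(=O)[C@H]12 | intermediate
20 | C1,C10-cis-diol dienone (both hydroxyls cis to H-9 and the C3 methyl) | O[C@H]1C[C@]2(C)C=CC(C)=CC(=O)[C@@H]2[C@]1(O)C(C)C | intermediate
21 | C1 acetate of 20 | CC(=O)O[C@H]1C[C@]2(C)C=CC(C)=CC(=O)[C@@H]2[C@]1(O)C(C)C | intermediate
22 | C4,C5-epoxide of 21 (oxygen cis to the C3 methyl) | CC(=O)O[C@H]1C[C@]2(C)[C@H]3O[C@H]3C(C)=CC(=O)[C@@H]2[C@]1(O)C(C)C | intermediate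
23 | C1 acetate C4,C10-diol C6-en-8-one | CC(=O)O[C@H]1C[C@]2(C)[C@@H](O)CC(C)=CC(=O)[C@@H]2[C@]1(O)C(C)C | intermediate
24 | C4 triethylsilyl ether of 23 | CC(=O)O[C@H]1C[C@]2(C)[C@@H](O[Si](CC)(CC)CC)CC(C)=CC(=O)[C@@H]2[C@]1(O)C(C)C | intermediate
25 | C8 alcohol from 24 (hydroxyl cis to C10) | CC(=O)O[C@H]1C[C@]2(C)[C@@H](O[Si](CC)(CC)CC)CC(C)=C[C@H](O)[C@@H]2[C@]1(O)C(C)C | intermediate
26 | 4-(tert-butyldimethylsilyloxy)benzoic acid | O=C(O)c1ccc(O[Si](C)(C)C(C)(C)C)cc1 | starting material
27 | C8 4-(tert-butyldimethylsilyloxy)benzoate of 25 | CC(=O)O[C@H]1C[C@]2(C)[C@@H](O[Si](CC)(CC)CC)CC(C)=C[C@H](OC(=O)c3ccc(O[Si](C)(C)C(C)(C)C)cc3)[C@@H]2[C@]1(O)C(C)C | intermediate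
28 | CNP0146780.2 (C1 acetate, C8 4-hydroxybenzoate, C4 and C10 free hydroxyls) | CC(=O)O[C@H]1C[C@]2(C)[C@@H](O)CC(C)=C[C@H](OC(=O)c3ccc(O)cc3)[C@@H]2[C@]1(O)C(C)C | target

**Step count**

Total steps: 20. Longest linear sequence: 20 steps (from 1).

**Steps most likely to fail**

Step 4. The weakly nucleophilic enol ether may lose to 5-exo-dig closure, to attack by the carbonyl oxygen, or to gold-catalysed hydration of the alkyne. The fallback sets out from 6 and switches from π-acid activation to a radical ring closure. The enol ether is hydrolysed (1 M HCl, THF, rt) to (4R)-4-[(1R)-1-(triisopropylsilyloxy)but-2-yn-1-yl]cyclopentane-1,3-dione F1. F1 is then treated with Mn(OAc)3·2H2O in EtOH at rt: the trivalent-manganese enolate gives the C5 radical, which adds 6-endo to the alkyne at the methyl-bearing carbon, and the vinyl radical takes hydrogen from the solvent. The fallback comes back to the route at 7.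

Step 9. The alkoxide may fragment heterolytically at C10–C5 (the leaving carbanion is doubly allylic), or proton transfer may scramble the enolate before triflation. The fallback sets out from 13 and avoids the alkoxide altogether. Silylation (Me3SiCl, imidazole, DMF) gives the trimethylsilyl ether of 13 F2, and a neutral thermal siloxy-Cope rearrangement (o-dichlorobenzene, about 180 °C) delivers the trimethylsilyl enol ether F3 with the same enforced cis fusion. MeLi in THF at 0 °C cleaves the Si–O bond to the lithium enolate F4, which is triflated with the same chloropyridyl triflimide. The fallback comes back at 16.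

Step 15. Facial selectivity of peracid attack on C4=C5 may be poor, because the alkene is flanked by the C3 methyl on one face and the ring methylene C2 on the other. The fallback sets out from 20 and changes the control element from sterics to hydroxyl direction. The free C1/C10 diol, which lies entirely on the convex face, delivers the oxidant in a VO(acac)2-catalysed epoxidation with t-BuOOH (CH2Cl2, rt) to give the epoxy diol F5. Selective acetylation of the secondary hydroxyl (Ac2O, pyridine, DMAP) then comes back to the route at 22.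

Further compounds
F1 | step 4 | (4R)-4-[(1R)-1-(triisopropylsilyloxy)but-2-yn-1-yl]cyclopentane-1,3-dione | O=C1CC(=O)[C@@H]([C@@H](O[Si](C(C)C)(C(C)C)C(C)C)C#CC)C1
F2 | step 9 | trimethylsilyl ether of 13 | C=C[C@]1(O[Si](C)(C)C)[C@H]2[C@@H](O[Si](C(C)C)(C(C)C)C(C)C)C=C(C)[C@@H]1C=C2C
F3 | step 9 | trimethylsilyl enol ether of the cis-fused hydroazulenone | C[Si](C)(C)OC1=CC[C@]2(C)C=CC(C)=C[C@H](O[Si](C(C)C)(C(C)C)C(C)C)[C@H]12
F4 | step 9 | lithium enolate of the cis-fused hydroazulenone | [Li+].[O-]C1=CC[C@]2(C)C=CC(C)=C[C@H](O[Si](C(C)C)(C(C)C)C(C)C)[C@H]12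
F5 | step 15 | C4,C5-epoxy C1,C10-diol enone | O[C@H]1C[C@]2(C)[C@H]3O[C@H]3C(C)=CC(=O)[C@@H]2[C@]1(O)C(C)C
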